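(The data are simulated for substances that don't exist; scatter was added.)

At early times a flask shows how fast monomer in chains is made, and late times show how fast it is lost. What stands at the end is the balance of the two.

the same everywhere: initiator 0.2 mol%
- maple: free monomer 0.0016 M; run made earlier
- elm: free monomer 0.028 M; run made earlier
- winter: free monomer 0.0012 M; time 3.0 min
- dusk: free monomer 0.0025 M; time 3.0 min
- noon: free monomer 0.0050 M; time 3.0 min
- midnight: free monomer 0.010 M; time 3.0 min
- dawn: free monomer 0.020 M; time 3.0 min

| run | time / s | monomer in chains / % |
|---|---|---|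
| maple | 10.0 | 0 |
| maple | 15.0 | 0.3 |
| maple | 25.0 | 0.6 |
| maple | 40.0 | 0.5 |
| maple | 50.0 | 0.5 |
| maple | 80.0 | 2.3 |
| maple | 90.0 | 1.3 |
| elm | 12.0 | 23.5 |
| elm | 25.0 | 35.3 |
| elm | 40.0 | 37.1 |
| elm | 50.0 | 35.8 |
| elm | 60.0 | 31.1 |
| elm | 80.0 | 21.5 |
| elm | 90.0 | 17.9 |

(standard deviation of a reading: 0.5 percentage points)

- the earlier runs were read with a standard deviation of 0.5 percentage points
- on the list of suspects stand: free monomer + initiator -> living end + monomer in chains; free monomer + living end -> monomer in chains + living end; monomer in chains -> over-reaction product; initiator <-> dormant form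
- "hardly changes" means that all values lie within two and a half points (for a concentration: within two and a half percent of the largest)

- [monomer in chains] at the end for winter, dusk, noon, midnight, dawn, in this order
- the shape of the row from first to last (hardly changes / rises all the way / falls all the way / rises, then falls / falls, then rises)

I start from the loss. The elm run falls from 31.1% at 60.0 s to 17.9% at 90.0 s, and taking this as first order gives 54.3 s for τ, the time in which monomer in chains shrinks by a factor e. This is shorter than 3.0 min, so as a rough rule I treat the chains as a quasi-steady state: a flask still making them holds about the making rate r times τ. But elm may still be making chains over that stretch, so this τ is an apparent time and may run long.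

Next comes r. The first elm reading gives 5.48 × 10⁻⁴ M s⁻¹, and the maple reading at 25.0 s gives 3.84 × 10⁻⁷ M s⁻¹. If r grows as the charge to the power n, then n is 2.54.

The weak link is that single maple reading, which lies close to the scatter. So I reforge it with the maple readings from 40.0 s to 90.0 s. They are still on their way up and hold no steady level, so I divide their mean by τ and by the share of the steady level reached at their mean time, 0.698. This gives a mean making rate up to that time of 4.85 × 10⁻⁷ M s⁻¹, and n becomes 2.46.

At its early rate, elm would use its charge in 51.1 s. Scaling that time with n, the charge lasts about 3.0 min at 0.0118 M. Richer flasks should be past their peak by the end, so I expect a rise and then a fall, with noon near 4.33 × 10⁻⁴ M.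

The forecast differs. It gives 3.000 × 10⁻⁷ M, 2.000 × 10⁻⁶ M, 1.300 × 10⁻⁵ M, 8.300 × 10⁻⁵ M and 4.600 × 10⁻⁴ M, so its shape is rises all the way: “No maximum is expected, since the decay factor is the same for every run.”

The flasks give 1.68 × 10⁻⁵ M, 1.12 × 10⁻⁴ M, 4.63 × 10⁻⁴ M, 9.70 × 10⁻⁴ M and 7.72 × 10⁻⁴ M, so the shape is rises, then falls, turning at 0.012 M.

    free monomer + initiator → living end + monomer in chains (k = 16.7 M⁻¹ s⁻¹)
    free monomer + living end → monomer in chains + living end, rate k2*[living end]*[free monomer] (k = 901 M⁻¹ s⁻¹)
    monomer in chains → over-reaction product (k = 0.0305 s⁻¹)
    initiator ⇌ dormant form (K = 14.0, k = 0.367 s⁻¹)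

The loss step has a lifetime of 32.8 s, shorter than my apparent τ of 54.3 s. Carried to noon, r times τ gave 4.33 × 10⁻⁴ M, and the noon flask holds 4.63 × 10⁻⁴ M. The largest single effect on dawn is the step from monomer in chains to over-reaction product: without it, dawn ends at 0.0197 M instead of 7.72 × 10⁻⁴ M.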